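Everything rests on making ring B (C1, C8, C7, C6, C5, C9; C1 = acyl-bearing bridgehead, C9 = bridging ketone) by disconnecting C1–C8 and C5–C9. In that ring C1 carries three acyl carbons (C2, C9, C10) and is joined to the fully substituted C8 (methyl, homoprenyl) – the arrangement a Wolff 1,2-shift leaves behind. Thermolysis of an open-chain 2-diazo-1,3-diketone transfers C8 from carbonyl carbon C9 to the diazo carbon C1 with retention, and the acylketene so formed is acylated at C9 by C5 of a tethered aldehyde silyl enol ether, closing ring B in one operation. The precursor: diazo carbon flanked by the (R)-2-methylbutanoyl ketone and the C9 ketone on a lactone-derived C7/C8 stereodiad.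

Key step: step 14

Remarks on the chemistry: atom labels follow the bicyclo[3.3.1]nonane numbering of the target (C1 acylated bridgehead, C2–C4 the enolised diketone bridge of ring A, C5 the second bridgehead, C6–C8 the rest of ring B, C9 the bridging ketone, C10 the acyl carbonyl). The enol ether C5=C4 (16, 20–22) is assumed to be usable as an E/Z mixture and is drawn E, since its geometry is lost in step 14; enols are drawn as one tautomer.

**Step 1**
Reactants: 1 4-tert-butoxy-4-oxobutanoic acid; 2 (4R)-4-benzyl-1,3-oxazolidin-2-one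
Product: 4 tert-butyl 4-[(4R)-4-benzyl-2-oxo-1,3-oxazolidin-3-yl]-4-oxobutanoate, via mixed pivalic anhydride 3 (not isolated)
Conditions: t-BuCOCl, Et3N, THF, −20 °C; then 2, LiCl, −20 °C → rt
Reagents that add atoms: none
Why: N-acylation of the oxazolidinone auxiliary through the mixed pivalic anhydride, which is attacked at the unhindered succinyl carbonyl; no stereocentre is formed.

**Step 2**
Reactants: 4 succinyl imide; 5 1-bromo-3-methylbut-2-ene (prenyl bromide)
Product: 6 tert-butyl (3R)-3-[(4R)-4-benzyl-2-oxo-1,3-oxazolidine-3-carbonyl]-6-methylhept-5-enoate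
Conditions: NaN(SiMe3)2, THF, −78 °C; then 5, −78 → −45 °C
Reagents that add atoms: none
Why: Evans asymmetric alkylation, in which the imide α-CH2 is deprotonated in preference to the ester α-CH2 and the chelated Z-enolate is prenylated on the face away from the benzyl group, setting C7.

**Step 3**
Reactants: 6 alkylated imide
Product: 8 (4R)-4-(3-methylbut-2-en-1-yl)oxolan-2-one, via hydroxy ester 7 (not isolated)
Conditions: LiBH4, H2O (1 equiv), Et2O, 0 °C; then KOC(CH3)3 (0.1 equiv), THF, 0 °C → rt
Reagents that add atoms: none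
Why: reductive removal of the auxiliary (the imide is reduced, the tert-butyl ester spared) followed by alkoxide-catalysed 5-exo-trig lactonisation, run under base so that the prenyl alkene never meets acid; C7 is untouched.

**Step 4**
Reactants: 8 prenyl lactone
Product: 9 (3R,4R)-3-methyl-4-(3-methylbut-2-en-1-yl)oxolan-2-one
Conditions: LiN(i-Pr)2, THF, −78 °C; then MeI, −78 → −40 °C
Reagents that add atoms: iodomethane, CI
Why: lactone enolate alkylation with MeI entering trans to the C7 prenyl group; this α-configuration is erased again in step 6, so only clean mono-methylation matters.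

**Step 5**
Reactants: 10 5-bromo-2-methylpent-2-ene
Product: 11 5-iodo-2-methylpent-2-ene
Conditions: NaI, acetone, reflux
Reagents that add atoms: sodium iodide, [Na+].[I-]
Why: Finkelstein exchange driven by precipitation of NaBr gives the more reactive primary iodide needed for the quaternary alkylation.

**Step 6**
Reactants: 9 methyl lactone; 11 5-iodo-2-methylpent-2-ene
Product: 12 (3R,4R)-3-methyl-4-(3-methylbut-2-en-1-yl)-3-(4-methylpent-3-en-1-yl)oxolan-2-one
Conditions: LiN(i-Pr)2, THF, −78 °C; then 11, DMPU, −78 → −20 °C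
Reagents that add atoms: none
Why: alkylation of the α-methyl lactone enolate, whose planar five-membered ring is approached by the iodide on the face opposite the neighbouring C7 prenyl group, so homoprenyl ends trans and methyl cis to prenyl and the quaternary C8 is set.

**Step 7**
Reactants: 12 quaternary lactone
Product: 13 (3R)-3-[(2R)-1-hydroxy-5-methylhex-4-en-2-yl]-3,7-dimethyloct-6-en-2-one
Conditions: MeLi (1.2 equiv), Et2O, −78 °C; then aq. NH4Cl
Reagents that add atoms: methyllithium, [Li]C
Why: mono-addition of methyllithium to the lactone, whose lithium hemiketal next to the quaternary carbon survives at −78 °C and collapses only on work-up, giving the methyl ketone (carbonyl = C9, methyl = C1) in equilibrium with its cyclic hemiketal.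

**Step 8**
Reactants: 13 hydroxy ketone
Product: 14 (2R)-2-[(3R)-3,7-dimethyl-2-oxooct-6-en-3-yl]-5-methylhex-4-enal
Conditions: Dess–Martin periodinane, NaHCO3, CH2Cl2, 0 °C → rt
Reagents that add atoms: none
Why: Dess–Martin oxidation of the primary alcohol drains the hemiketal equilibrium and, being buffered and non-basic, should leave the α-stereocentre C7 of the new aldehyde intact; the keto aldehyde is used directly.

**Step 9**
Reactants: 14 keto aldehyde
Product: 15 (2E,4S)-4-[(3R)-3,7-dimethyl-2-oxooct-6-en-3-yl]-7-methylocta-2,6-dienal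
Conditions: Ph3P=CHCHO, toluene, 80 °C
Reagents that add atoms: (triphenylphosphoranylidene)acetaldehyde, O=CC=P(c1ccccc1)(c1ccccc1)c1ccccc1
Why: Wittig olefination with a stabilised ylide, which reacts with the aldehyde but not with the hindered methyl ketone, should give the (E)-enal and brings in C5 and C4; the weakly basic ylide should not epimerise C7.

**Step 10**
Reactants: 15 enal
Product: 16 (3R)-3-[(1E,4S)-1-(tert-butyldimethylsilyloxy)-7-methylocta-1,6-dien-4-yl]-3,7-dimethyloct-6-en-2-one
Conditions: t-BuMe2SiH, Pt2[(CH2=CHSiMe2)2O]3 (0.5 mol %), toluene, 60 °C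
Reagents that add atoms: tert-butyldimethylsilane, C[SiH](C)C(C)(C)C
Why: platinum-catalysed 1,4-hydrosilylation of the enal gives the aldehyde silyl enol ether C5=C4–OSi under neutral conditions, so neither base nor silyl triflate meets the methyl ketone, while the trisubstituted alkenes and the hindered ketone stay inert.

**Step 11**
Reactants: 17 (2R)-2-methylbutanoic acid
Product: 19 (2R)-N-methoxy-N,2-dimethylbutanamide, via acyl imidazole 18 (not isolated)
Conditions: 1,1'-carbonyldiimidazole, CH2Cl2, 0 °C → rt; then MeNH(OMe)·HCl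
Reagents that add atoms: N,O-dimethylhydroxylamine hydrochloride, CNOC.Cl
Why: Weinreb amide formation through the acyl imidazole, a coupling that should not epimerise a simple α-alkyl acid.

**Step 12**
Reactants: 16 silyl enol ether methyl ketone; 19 Weinreb amide
Product: 20 (3R,7R)-7-[(1E,4S)-1-(tert-butyldimethylsilyloxy)-7-methylocta-1,6-dien-4-yl]-3,7,11-trimethyldodec-10-ene-4,6-dione
Conditions: LiN(SiMe3)2 (2.2 equiv), THF, −78 °C; then 19, −78 → 0 °C; aq. NH4Cl
Reagents that add atoms: none
Why: crossed Claisen acylation of the methyl ketone enolate (C1 is the only enolisable position because C8 is quaternary) by the Weinreb amide, whose chelated adduct stops over-addition; the amide α-hydrogen is too weakly acidic for the silylamide, so the (R) centre should be kept, and the second equivalent of base only holds the product as its diketonate.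

**Step 13**
Reactants: 20 1,3-diketone
Product: 21 (3R,7R)-5-diazo-7-[(1E,4S)-1-(tert-butyldimethylsilyloxy)-7-methylocta-1,6-dien-4-yl]-3,7,11-trimethyldodec-10-ene-4,6-dione
Conditions: 4-AcNHC6H4SO2N3, Et3N, MeCN, 0 °C → rt
Reagents that add atoms: 4-acetamidobenzenesulfonyl azide, CC(=O)Nc1ccc(cc1)S(=O)(=O)N=[N+]=[N-]
Why: Regitz diazo transfer to the 1,3-diketone under amine base, fast enough at 0 °C that the sulfonyl azide should not engage the enol ether and too weakly basic to touch the acyl α-centre.

**Step 14**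
Reactants: 21 diazodiketone
Product: 24 (2R)-1-[(3Z,5S,6R)-2-hydroxy-3-(hydroxymethylidene)-6-methyl-5-(3-methylbut-2-en-1-yl)-6-(4-methylpent-3-en-1-yl)cyclohex-1-en-1-yl]-2-methylbutan-1-one, via acylketene 22 (not isolated), via silyl dienol ether 23 (not isolated)
Conditions: toluene (0.01 M), 140 °C, sealed tube; then 1 M HCl, THF, 0 °C
Reagents that add atoms: none
Why: Proposed new method: loss of N2 is coupled to a Wolff 1,2-shift of the fully substituted C8 from carbonyl carbon C9 to the diazo carbon C1 (new bond C1–C8, suprafacial, hence retention at C8), which turns C9 into the sp carbon of acylketene 22; the closest known reaction type is the thermal Wolff rearrangement of 2-diazo-1,3-diketones to α-oxoketenes followed by their C-acylation of enol ethers. C5 of the silyl enol ether then adds to C9 in the plane of the ketene C=O π* orbital, a six-membered closure (C9, C1, C8, C7, C6, C5) that is exo with respect to C9=O and leaves C1=C9 in the ring as the enolate; the concerted hetero-Diels–Alder mode seen between separate molecules would place a double bond at a bridgehead, so the stepwise Mukaiyama-type path should operate, the silyl group passing from the C4 oxocarbenium oxygen to the diketonate oxygen through a six-membered array (23) before acid removes it. No stereocentre is formed (C5 is trigonal in 24), and C7, C8 and the acyl α-carbon are not touched. The selectivity needed is migration of C8 and not of the sec-butyl carbon: heat is chosen over light so that the acyl rotamers equilibrate before nitrogen leaves and the choice falls to the two transition states, where the tertiary, more electron-rich C8 is the better migrating group and its shift relieves the congestion at the C9 carbonyl; this is the one real uncertainty of the route. Capture by C5 and not by the two trisubstituted alkenes, which could also reach C9 through six-membered arrays, rests on the far higher nucleophilicity of the enol ether, and high dilution should keep the ketene from dimerising.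

**Step 15**
Reactants: 24 ring B hydroxymethylene triketone; 5 1-bromo-3-methylbut-2-ene
Product: 25 (1R,4R,5S)-2-hydroxy-4-methyl-3-[(2R)-2-methylbutanoyl]-1,5-bis(3-methylbut-2-en-1-yl)-4-(4-methylpent-3-en-1-yl)cyclohex-2-ene-1-carbaldehyde
Conditions: K2CO3 (1.1 equiv), acetone, 0 °C → rt
Reagents that add atoms: none
Why: C-alkylation of the hydroxymethylene ketone anion (the most acidic site; the C1 diketone is less acidic and shielded by C8) with the allylic bromide, the electrophile entering axially on the half-chair that keeps the C7 prenyl equatorial, that is on the face opposite the C7 prenyl and the axial C8 methyl, which sets C5 with the formyl carbon C4 cis to the C7 prenyl.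

**Step 16**
Reactants: 25 C5-prenylated aldehyde; 26 ethoxyethyne
Product: 27 (2R)-1-[(3S,5S,6R)-3-(3-ethoxy-1-hydroxyprop-2-yn-1-yl)-2-hydroxy-6-methyl-3,5-bis(3-methylbut-2-en-1-yl)-6-(4-methylpent-3-en-1-yl)cyclohex-1-en-1-yl]-2-methylbutan-1-one (both carbinol epimers)
Conditions: LiN(SiMe3)2 (1.05 equiv), THF, −78 °C; then LiC≡COEt (from 26, n-BuLi; 1.5 equiv), −78 °C; AcOH
Reagents that add atoms: none
Why: 1,2-addition of lithium ethoxyacetylide to the neopentyl, non-enolisable aldehyde after the β-diketone has been turned into its lithium enolate, which masks the C9 and C10 carbonyls and blocks retro-aldol loss of C4; the new carbinol centre is a mixture and disappears in step 17.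

**Step 17**
Reactants: 27 propargylic alcohol
Product: 28 (2R)-1-[(3R,5S,6R)-3-(3-ethoxyprop-2-ynoyl)-2-hydroxy-6-methyl-3,5-bis(3-methylbut-2-en-1-yl)-6-(4-methylpent-3-en-1-yl)cyclohex-1-en-1-yl]-2-methylbutan-1-one
Conditions: MnO2, CH2Cl2, rt
Reagents that add atoms: none
Why: manganese dioxide oxidation, selective for the propargylic alcohol and neutral, so that Meyer–Schuster rearrangement of the ethoxyethynyl carbinol is avoided and the enolised diketone is spared.

**Step 18**
Reactants: 28 ethoxy ynone
Product: 29 (1R,5S,7S,8R)-2-ethoxy-8-methyl-1-[(2R)-2-methylbutanoyl]-5,7-bis(3-methylbut-2-en-1-yl)-8-(4-methylpent-3-en-1-yl)bicyclo[3.3.1]non-2-ene-4,9-dione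
Conditions: Ph3PAuNTf2 (5 mol %), 4 Å MS, CH2Cl2, rt
Reagents that add atoms: none
Why: gold-catalysed Conia-ene carbocyclisation (6-endo-dig), in which π-activation of the push–pull alkyne by the monovalent gold cation makes C2 (β to the ketone and α to OEt) the electrophile for the enol carbon C1 and protodeauration gives the vinylogous ester; C1 is set by the ring itself, because the three-atom bridge can only span the face of ring B on which C4 stands, so its configuration follows from C5.

**Step 19**
Reactants: 29 bicyclic ethyl enol ether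
Product: 30 (1S,5S,7S,8R)-4-hydroxy-8-methyl-1-[(2R)-2-methylbutanoyl]-5,7-bis(3-methylbut-2-en-1-yl)-8-(4-methylpent-3-en-1-yl)bicyclo[3.3.1]non-3-ene-2,9-dione
Conditions: NaSEt, DMF, 60 °C; then aq. NH4Cl
Reagents that add atoms: none
Why: SN2 O-dealkylation of the vinylogous ethyl ester by thiolate frees the enolised 1,3-diketone without acid (prenyl groups) or hydroxide (bridgehead acyl group, acyl α-centre), thiolate addition at C2 being reversible and unproductive.

**Compound list**

1 | 4-tert-butoxy-4-oxobutanoic acid | CC(C)(C)OC(=O)CCC(=O)O | starting material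
2 | (4R)-4-benzyl-1,3-oxazolidin-2-one | O=C1N[C@H](Cc2ccccc2)CO1 | starting material
3 | 4-tert-butoxy-4-oxobutanoic pivalic anhydride (not isolated) | CC(C)(C)OC(=O)CCC(=O)OC(=O)C(C)(C)C | intermediate
4 | tert-butyl 4-[(4R)-4-benzyl-2-oxo-1,3-oxazolidin-3-yl]-4-oxobutanoate | CC(C)(C)OC(=O)CCC(=O)N1[C@H](Cc2ccccc2)COC1=O | intermediate
5 | 1-bromo-3-methylbut-2-ene | CC(C)=CCBr | starting material
6 | tert-butyl (3R)-3-[(4R)-4-benzyl-2-oxo-1,3-oxazolidine-3-carbonyl]-6-methylhept-5-enoate | CC(C)(C)OC(=O)C[C@@H](CC=C(C)C)C(=O)N1[C@H](Cc2ccccc2)COC1=O | intermediate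
7 | tert-butyl (3R)-3-(hydroxymethyl)-6-methylhept-5-enoate (not isolated) | CC(C)(C)OC(=O)C[C@@H](CC=C(C)C)CO | intermediate
8 | (4R)-4-(3-methylbut-2-en-1-yl)oxolan-2-one | O=C1C[C@@H](CC=C(C)C)CO1 | intermediate
9 | (3R,4R)-3-methyl-4-(3-methylbut-2-en-1-yl)oxolan-2-one | O=C1OC[C@H](CC=C(C)C)[C@H]1C | intermediate
10 | 5-bromo-2-methylpent-2-ene | CC(C)=CCCBr | starting material
11 | 5-iodo-2-methylpent-2-ene | CC(C)=CCCI | intermediate
12 | (3R,4R)-3-methyl-4-(3-methylbut-2-en-1-yl)-3-(4-methylpent-3-en-1-yl)oxolan-2-one | O=C1OC[C@H](CC=C(C)C)[C@@]1(C)CCC=C(C)C | intermediate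
13 | (3R)-3-[(2R)-1-hydroxy-5-methylhex-4-en-2-yl]-3,7-dimethyloct-6-en-2-one | CC(=O)[C@](C)(CCC=C(C)C)[C@@H](CC=C(C)C)CO | intermediate
14 | (2R)-2-[(3R)-3,7-dimethyl-2-oxooct-6-en-3-yl]-5-methylhex-4-enal | CC(=O)[C@](C)(CCC=C(C)C)[C@@H](CC=C(C)C)C=O | intermediate
15 | (2E,4S)-4-[(3R)-3,7-dimethyl-2-oxooct-6-en-3-yl]-7-methylocta-2,6-dienal | CC(=O)[C@](C)(CCC=C(C)C)[C@@H](CC=C(C)C)/C=C/C=O | intermediate
16 | (3R)-3-[(1E,4S)-1-(tert-butyldimethylsilyloxy)-7-methylocta-1,6-dien-4-yl]-3,7-dimethyloct-6-en-2-one | CC(=O)[C@](C)(CCC=C(C)C)[C@@H](CC=C(C)C)C/C=C/O[Si](C)(C)C(C)(C)C | intermediate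
17 | (2R)-2-methylbutanoic acid | CC[C@@H](C)C(=O)O | starting material
18 | (2R)-1-(imidazol-1-yl)-2-methylbutan-1-one (not isolated) | CC[C@@H](C)C(=O)n1ccnc1 | intermediate
19 | (2R)-N-methoxy-N,2-dimethylbutanamide | CC[C@@H](C)C(=O)N(C)OC | intermediate
20 | (3R,7R)-7-[(1E,4S)-1-(tert-butyldimethylsilyloxy)-7-methylocta-1,6-dien-4-yl]-3,7,11-trimethyldodec-10-ene-4,6-dione | CC[C@@H](C)C(=O)CC(=O)[C@](C)(CCC=C(C)C)[C@@H](CC=C(C)C)C/C=C/O[Si](C)(C)C(C)(C)C | intermediate
21 | (3R,7R)-5-diazo-7-[(1E,4S)-1-(tert-butyldimethylsilyloxy)-7-methylocta-1,6-dien-4-yl]-3,7,11-trimethyldodec-10-ene-4,6-dione | CC[C@@H](C)C(=O)C(=[N+]=[N-])C(=O)[C@](C)(CCC=C(C)C)[C@@H](CC=C(C)C)C/C=C/O[Si](C)(C)C(C)(C)C | intermediate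
22 | acylketene: C8 on C1, C9 as the ketene carbon (not isolated) | CC[C@@H](C)C(=O)C(=C=O)[C@](C)(CCC=C(C)C)[C@@H](CC=C(C)C)C/C=C/O[Si](C)(C)C(C)(C)C | intermediate
23 | ring B C9 O-silyl enol ether with the formyl group on C5, C5 epimers (not isolated) | CC[C@@H](C)C(=O)C1=C(O[Si](C)(C)C(C)(C)C)C(C=O)C[C@H](CC=C(C)C)[C@@]1(C)CCC=C(C)C | intermediate
24 | (2R)-1-[(3Z,5S,6R)-2-hydroxy-3-(hydroxymethylidene)-6-methyl-5-(3-methylbut-2-en-1-yl)-6-(4-methylpent-3-en-1-yl)cyclohex-1-en-1-yl]-2-methylbutan-1-one | OC1=C(C(=O)[C@H](C)CC)[C@](C)(CCC=C(C)C)[C@@H](CC=C(C)C)C/C1=C/O | intermediate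
25 | (1R,4R,5S)-2-hydroxy-4-methyl-3-[(2R)-2-methylbutanoyl]-1,5-bis(3-methylbut-2-en-1-yl)-4-(4-methylpent-3-en-1-yl)cyclohex-2-ene-1-carbaldehyde | CC[C@@H](C)C(=O)C1=C(O)[C@](CC=C(C)C)(C=O)C[C@H](CC=C(C)C)[C@@]1(C)CCC=C(C)C | intermediate
26 | ethoxyethyne | CCOC#C | starting material
27 | (2R)-1-[(3S,5S,6R)-3-(3-ethoxy-1-hydroxyprop-2-yn-1-yl)-2-hydroxy-6-methyl-3,5-bis(3-methylbut-2-en-1-yl)-6-(4-methylpent-3-en-1-yl)cyclohex-1-en-1-yl]-2-methylbutan-1-one, carbinol epimers | CC[C@@H](C)C(=O)C1=C(O)[C@](CC=C(C)C)(C(O)C#COCC)C[C@H](CC=C(C)C)[C@@]1(C)CCC=C(C)C | intermediate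
28 | (2R)-1-[(3R,5S,6R)-3-(3-ethoxyprop-2-ynoyl)-2-hydroxy-6-methyl-3,5-bis(3-methylbut-2-en-1-yl)-6-(4-methylpent-3-en-1-yl)cyclohex-1-en-1-yl]-2-methylbutan-1-one | CC[C@@H](C)C(=O)C1=C(O)[C@](CC=C(C)C)(C(=O)C#COCC)C[C@H](CC=C(C)C)[C@@]1(C)CCC=C(C)C | intermediate
29 | (1R,5S,7S,8R)-2-ethoxy-8-methyl-1-[(2R)-2-methylbutanoyl]-5,7-bis(3-methylbut-2-en-1-yl)-8-(4-methylpent-3-en-1-yl)bicyclo[3.3.1]non-2-ene-4,9-dione | CC[C@@H](C)C(=O)[C@]12C(OCC)=CC(=O)[C@](CC=C(C)C)(C[C@H](CC=C(C)C)[C@@]1(C)CCC=C(C)C)C2=O | intermediate
30 | (1S,5S,7S,8R)-4-hydroxy-8-methyl-1-[(2R)-2-methylbutanoyl]-5,7-bis(3-methylbut-2-en-1-yl)-8-(4-methylpent-3-en-1-yl)bicyclo[3.3.1]non-3-ene-2,9-dione | CC[C@@H](C)C(=O)[C@]12C(=O)C=C(O)[C@](CC=C(C)C)(C[C@H](CC=C(C)C)[C@@]1(C)CCC=C(C)C)C2=O | target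

**Step count and risks**

Total step count: 19. Longest linear sequence: 17 steps (steps 1–4, 6–10 and 12–19); steps 5 and 11 are side branches.

Steps most likely to fail:

1. Step 14. The 1,2-shift may take the sec-butyl carbon instead of C8 (the bulkier acyl group is the one less readily brought anti to the departing nitrogen), or the ketene may dimerise before C5 reaches it. The fallback makes the same two bonds one at a time by established reactions, setting out from methyl ketone 16 and returning at 24. Detrifluoroacetylative diazo transfer (LiN(SiMe3)2, CF3CO2CH2CF3; then MeSO2N3, Et3N, MeCN) passes through the trifluoromethyl diketone F1 to the diazomethyl ketone F2. Its Wolff rearrangement under Arndt–Eistert conditions (hν, THF–H2O), where C8 is the only group able to migrate, gives the homologated acid F3 (C1–C8 made, the carboxyl carbon being C9). 1-Chloro-N,N,2-trimethylprop-1-en-1-amine turns F3 into the acid chloride F4, which acylates the tethered silyl enol ether at C5 (catalytic ZnCl2) to give the hydroxymethylene ketone F5 (C5–C9 made). Acylation of the α′-dianion of F5 (LiN(i-Pr)2, 2.2 equiv) at C1 with Weinreb amide 19 returns to 24.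

2. Step 18. The enol oxygen on C9 may add to the gold-activated alkyne in place of C1 (closure to a pyranone), or the ynol ether may be hydrated by traces of water. The fallback closes ring A by acylation instead of hydroalkylation, setting out from ynone 28 and returning at the target 30, so that 29 is by-passed. Heating 28 in toluene at 120 °C expels ethylene by retro-ene fragmentation of the ethoxyalkyne and gives the acylketene F6. O-acylation of the enol by this ketene is reversible at that temperature, whereas C-acylation at C1 is not, because the product enolises between C2 and C4.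

3. Step 15. The prenyl group may enter on the wrong face of C5 (cis to the C7 prenyl) or on the hydroxymethylene oxygen. The fallback replaces substrate control by catalyst control, setting out from 24 and returning at 25: the prenyl group is delivered as a π-allyl palladium complex (Pd2(dibenzylideneacetone)3, one enantiomer of N,N'-(cyclohexane-1,2-diyl)bis[2-(diphenylphosphino)benzamide] chosen by screening, prenyl methyl carbonate, toluene). This Tsuji–Trost alkylation is C-selective for soft β-dicarbonyl anions, attacks the unsubstituted allyl terminus, and lets the ligand override the bias of the ring; no new intermediate arises.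

**Further compounds**

F1 | step 14 | (5R)-5-[(1E,4S)-1-(tert-butyldimethylsilyloxy)-7-methylocta-1,6-dien-4-yl]-1,1,1-trifluoro-5,9-dimethyldec-8-ene-2,4-dione | O=C(CC(=O)[C@](C)(CCC=C(C)C)[C@@H](CC=C(C)C)C/C=C/O[Si](C)(C)C(C)(C)C)C(F)(F)F
F2 | step 14 | (3R)-1-diazo-3-[(1E,4S)-1-(tert-butyldimethylsilyloxy)-7-methylocta-1,6-dien-4-yl]-3,7-dimethyloct-6-en-2-one | [N-]=[N+]=CC(=O)[C@](C)(CCC=C(C)C)[C@@H](CC=C(C)C)C/C=C/O[Si](C)(C)C(C)(C)C
F3 | step 14 | (3S)-3-[(1E,4S)-1-(tert-butyldimethylsilyloxy)-7-methylocta-1,6-dien-4-yl]-3,7-dimethyloct-6-enoic acid | OC(=O)C[C@](C)(CCC=C(C)C)[C@@H](CC=C(C)C)C/C=C/O[Si](C)(C)C(C)(C)C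
F4 | step 14 | (3S)-3-[(1E,4S)-1-(tert-butyldimethylsilyloxy)-7-methylocta-1,6-dien-4-yl]-3,7-dimethyloct-6-enoyl chloride | ClC(=O)C[C@](C)(CCC=C(C)C)[C@@H](CC=C(C)C)C/C=C/O[Si](C)(C)C(C)(C)C
F5 | step 14 | (3S,4S,6Z)-6-(hydroxymethylidene)-3-methyl-4-(3-methylbut-2-en-1-yl)-3-(4-methylpent-3-en-1-yl)cyclohexan-1-one | O/C=C1/C[C@H](CC=C(C)C)[C@@](C)(CCC=C(C)C)CC1=O
F6 | step 18 | acylketene from 28: 3-oxoprop-2-enoyl (C4(=O)–C3H=C2=O) group on C5 in place of the ethoxypropynoyl group | CC[C@@H](C)C(=O)C1=C(O)[C@](CC=C(C)C)(C(=O)C=C=O)C[C@H](CC=C(C)C)[C@@]1(C)CCC=C(C)C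
F0 | step 15 | none | none
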